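**Plan**

- Retrosynthesis: first the two O-protecting groups are cut (isopropyl on the naphthalene oxygen para to the linkage, methyl on O8 of the tetralone), then the bond between C4 of the tetralone and C1 of the naphthalene. This gives an arylboronate and a ring-fused ortho-quinone methide (o-QM).
- Enabling feature: the phenolic oxygen at C5 of ring B (the hydroquinone ring) is ortho to the benzylic C4 of ring A (the cyclohexanone ring), so O5–C5–C4a–C4 can become O=C5–C4a=C4. Ring A locks this methide in the E geometry, and the O8 methyl ether blocks its quinone tautomer.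
- Forward, naphthalene fragment: naphthalene-1,5-diol is monomethylated, brominated para to the free OH, protected as the isopropyl ether and borylated.
- Forward, tetralone fragment: 5-hydroxy-1-tetralone is para-methoxylated by oxidation to the p-quinone monoketal and reduction in the same flask (this installs O8 as its methyl ether), acetylated, then brominated at C4 and converted to the sulfone.
- Union and stereochemistry: the fragments are joined by a rhodium-catalysed asymmetric 1,4-arylation of the o-QM released in situ, where the chiral diene on rhodium sets the single stereocentre (C4, S); BCl3 then removes both protecting groups.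

Key step: step 8

Assumption: the sense of induction of a chiral diene on this ring-fused o-QM cannot be predicted with certainty; the ligand enantiomer is chosen in a pilot run to deliver the (S) product.

**Route**

Step 1
Reactants: 1 naphthalene-1,5-diol
Product: 2 5-methoxynaphthalen-1-ol
Conditions: MeI (1.0 equiv), K2CO3 (1.0 equiv), acetone, reflux, N2
Reagents that add atoms: iodomethane CI
Why: Williamson monomethylation of the symmetric diol with one equivalent of base and electrophile; the statistical mixture is separated (the mono-ether is extracted into dilute NaOH away from the diether and chromatographed from the diol).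

Step 2
Reactants: 2 5-methoxynaphthalen-1-ol
Product: 3 4-bromo-5-methoxynaphthalen-1-ol
Conditions: NBS (1.0 equiv), MeCN, −30 → 0 °C, dark
Reagents that add atoms: N-bromosuccinimide O=C1CCC(=O)N1Br
Why: Electrophilic aromatic bromination; the free hydroxyl is the strongest donor and directs para to C4 (the position that 1,5-dialkoxynaphthalenes also use in spite of the peri oxygen), so attack at C8 and C2 should stay minor.

Step 3
Reactants: 3 4-bromo-5-methoxynaphthalen-1-ol
Product: 4 4-bromo-1-isopropoxy-5-methoxynaphthalene
Conditions: 2-bromopropane (excess), K2CO3, DMF, 60 °C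
Reagents that add atoms: 2-bromopropane CC(C)Br
Why: Williamson ether synthesis; the isopropyl ether should survive organolithium, base and rhodium, and is the alkyl ether that BCl3 removes next to a plain aryl methyl ether.

Step 4
Reactants: 4 4-bromo-1-isopropoxy-5-methoxynaphthalene
Product: 6 2-(4-isopropoxy-8-methoxynaphthalen-1-yl)-4,4,5,5-tetramethyl-1,3,2-dioxaborolane, via (4-isopropoxy-8-methoxynaphthalen-1-yl)lithium 5 (not isolated)
Conditions: n-BuLi (1.1 equiv), THF, −78 °C; 2-isopropoxy-4,4,5,5-tetramethyl-1,3,2-dioxaborolane, −78 °C → rt; 1 M HCl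
Reagents that add atoms: 2-isopropoxy-4,4,5,5-tetramethyl-1,3,2-dioxaborolane CC(C)OB1OC(C)(C)C(C)(C)O1
Why: Bromine–lithium exchange at −78 °C outruns ortho-lithiation, the peri methoxy oxygen holds the aryllithium, and the borate ester traps it (lithiation–borylation).

Step 5
Reactants: 7 5-hydroxy-3,4-dihydronaphthalen-1(2H)-one
Product: 9 5-hydroxy-8-methoxy-3,4-dihydronaphthalen-1(2H)-one, via quinone monoketal 8 (not isolated)
Conditions: PhI(OAc)2 (2.2 equiv), MeOH, 0 °C → rt; then Zn dust (excess), AcOH, same flask, 25 °C
Reagents that add atoms: methanol CO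
Why: Oxidative dearomatisation of a phenol with a free para position by a trivalent iodine reagent in methanol places methanol para to the phenolic oxygen (C8), and because the p-methoxyphenol so formed is oxidised faster than 7 the oxidation is driven on to the p-quinone monoketal 8, which zinc in acetic acid then reduces in the same flask (two electrons, loss of one methoxide, re-aromatisation of ring B) so that all material converges on the p-methoxyphenol 9 with O8 in place as its methyl ether.

Step 6
Reactants: 9 5-hydroxy-8-methoxy-3,4-dihydronaphthalen-1(2H)-one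
Product: 10 4-methoxy-5-oxo-5,6,7,8-tetrahydronaphthalen-1-yl acetate
Conditions: Ac2O, pyridine, DMAP (cat.), CH2Cl2, 0 °C → rt
Reagents that add atoms: acetic anhydride CC(=O)OC(C)=O
Why: DMAP-catalysed acetylation of the phenol (nucleophilic acyl substitution) masks the 5-OH, which lowers the reactivity of ring B toward electrophilic bromine in step 7 and is released again by base in step 8.

Step 7
Reactants: 10 4-methoxy-5-oxo-5,6,7,8-tetrahydronaphthalen-1-yl acetate
Product: 12 4-methoxy-5-oxo-8-tosyl-5,6,7,8-tetrahydronaphthalen-1-yl acetate (racemic), via benzylic bromide 11 (not isolated)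
Conditions: NBS (1.05 equiv), visible-light LED, PhCF3, 25 °C; then sodium 4-methylbenzenesulfinate (2 equiv), DMF, 25 °C
Reagents that add atoms: sodium 4-methylbenzenesulfinate Cc1ccc(S(=O)[O-])cc1.[Na+]
Why: Wohl–Ziegler bromination at C4, the only benzylic CH2 (the acetate lowers the ring's reactivity toward electrophilic bromine and the C2–H next to the ketone is polarity-mismatched for the bromine atom), followed by S-alkylation of the sulfinate (SN2) to the benzylic sulfone; C4 is racemic here and is erased in step 8.

Step 8
Reactants: 12 4-methoxy-5-oxo-8-tosyl-5,6,7,8-tetrahydronaphthalen-1-yl acetate (racemic); 6 2-(4-isopropoxy-8-methoxynaphthalen-1-yl)-4,4,5,5-tetramethyl-1,3,2-dioxaborolane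
Product: 15 (S)-5-hydroxy-4-(4-isopropoxy-8-methoxynaphthalen-1-yl)-8-methoxy-3,4-dihydronaphthalen-1(2H)-one, via phenol sulfone 13 (not isolated), via ortho-quinone methide 14 (not isolated)
Conditions: [RhCl(C2H4)2]2 (2.5 mol %), 2,5-diphenylbicyclo[2.2.2]octa-2,5-diene (5.5 mol %, the one enantiomer that gives (S)-15), 6 (2.0 equiv), aq. KOH (3.0 equiv), toluene/H2O, 50 °C, degassed; 1 M HCl work-up
Reagents that add atoms: none
Why: Aqueous KOH cleaves the aryl acetate of 12, the phenoxide of 13 expels p-toluenesulfinate in a reversible 1,4-elimination to give o-QM 14, and the aryl–rhodium species (monovalent rhodium, formed by transmetalation from 6) delivers its aryl group to the exocyclic methide carbon C4 across C4=C4a–C5=O, so that ring B re-aromatises as the rhodium aryloxide and water releases phenol 15 and returns Rh–OH. The closest known reaction type is the rhodium/chiral-diene-catalysed asymmetric 1,4-addition (Hayashi–Miyaura reaction) of arylboron reagents to o-QMs released in situ from phenolic benzylic sulfones or amines. No ring is closed. The new stereocentre C4 is under catalyst control: the C2-symmetric diene lets the flat o-QM bind rhodium through one face of C4=C4a only, and because ring A allows only the E methide, face selection translates directly into the C4 configuration while the racemic centre of 12 is erased. The step needs attack at C4 rather than at C7 or the C1 carbonyl, which aromatisation of ring B (gained only by C4 attack) secures, and it needs a defined position on the naphthalene, which the boron at C1 secures. Loss of the o-QM by a [1,5]-hydrogen shift is excluded because C3 is held anti to O5, the O8 methyl ether blocks tautomerisation to a quinone, and the sulfinate reservoir with biphasic base keeps the o-QM concentration low.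

Step 9
Reactants: 15 (S)-5-hydroxy-4-(4-isopropoxy-8-methoxynaphthalen-1-yl)-8-methoxy-3,4-dihydronaphthalen-1(2H)-one
Product: 16 (S)-5,8-dihydroxy-4-(4-hydroxy-8-methoxynaphthalen-1-yl)-3,4-dihydronaphthalen-1(2H)-one
Conditions: BCl3 (6 equiv), CH2Cl2, −78 → 0 °C; MeOH, then aq. NaHCO3
Reagents that add atoms: none
Why: BCl3 cleaves the aryl isopropyl ether and, by chelation to the C1 carbonyl, the peri methyl ether at C8, while the naphthalene methyl ether has no chelating partner and should stay; no bond at C4 is touched.

**Compound list**

1 | naphthalene-1,5-diol | Oc1cccc2c(O)cccc12 | starting material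
2 | 5-methoxynaphthalen-1-ol | COc1cccc2c(O)cccc12 | intermediate
3 | 4-bromo-5-methoxynaphthalen-1-ol | COc1cccc2c(O)ccc(Br)c12 | intermediate
4 | 4-bromo-1-isopropoxy-5-methoxynaphthalene | COc1cccc2c(OC(C)C)ccc(Br)c12 | intermediate
5 | (4-isopropoxy-8-methoxynaphthalen-1-yl)lithium (not isolated) | COc1cccc2c(OC(C)C)ccc([Li])c12 | intermediate
6 | 2-(4-isopropoxy-8-methoxynaphthalen-1-yl)-4,4,5,5-tetramethyl-1,3,2-dioxaborolane | COc1cccc2c(OC(C)C)ccc(B3OC(C)(C)C(C)(C)O3)c12 | intermediate
7 | 5-hydroxy-3,4-dihydronaphthalen-1(2H)-one (5-hydroxy-1-tetralone) | O=C1CCCc2c(O)cccc12 | starting material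
8 | 8,8-dimethoxy-3,4-dihydronaphthalene-1,5(2H,8H)-dione (p-quinone monoketal, not isolated) | COC1(OC)C=CC(=O)C2=C1C(=O)CCC2 | intermediate
9 | 5-hydroxy-8-methoxy-3,4-dihydronaphthalen-1(2H)-one | O=C1CCCc2c(O)ccc(OC)c12 | intermediate
10 | 4-methoxy-5-oxo-5,6,7,8-tetrahydronaphthalen-1-yl acetate | CC(=O)Oc1ccc(OC)c2c1CCCC2=O | intermediate
11 | 8-bromo-4-methoxy-5-oxo-5,6,7,8-tetrahydronaphthalen-1-yl acetate (racemic, not isolated) | CC(=O)Oc1ccc(OC)c2c1C(Br)CCC2=O | intermediate
12 | 4-methoxy-5-oxo-8-tosyl-5,6,7,8-tetrahydronaphthalen-1-yl acetate (racemic) | CC(=O)Oc1ccc(OC)c2c1C(CCC2=O)S(=O)(=O)c1ccc(C)cc1 | intermediate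
13 | 5-hydroxy-8-methoxy-4-tosyl-3,4-dihydronaphthalen-1(2H)-one (racemic, present as its potassium phenoxide, not isolated) | COc1ccc(O)c2c1C(=O)CCC2S(=O)(=O)c1ccc(C)cc1 | intermediate
14 | 8-methoxy-2,3-dihydronaphthalene-1,5-dione (ring-fused E ortho-quinone methide, not isolated) | COC1=C2C(=O)CCC=C2C(=O)C=C1 | intermediate
15 | (S)-5-hydroxy-4-(4-isopropoxy-8-methoxynaphthalen-1-yl)-8-methoxy-3,4-dihydronaphthalen-1(2H)-one | COc1cccc2c(OC(C)C)ccc([C@@H]3CCC(=O)c4c(OC)ccc(O)c43)c12 | intermediate
16 | (S)-5,8-dihydroxy-4-(4-hydroxy-8-methoxynaphthalen-1-yl)-3,4-dihydronaphthalen-1(2H)-one | COc1cccc2c(O)ccc([C@@H]3CCC(=O)c4c(O)ccc(O)c43)c12 | target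

**Step count**

Total steps: 9. Longest linear sequence: 6 (steps 1, 2, 3, 4, 8, 9).

**Steps most likely to fail**

Step 8. The o-QM may be lost by base-mediated proton loss from C3 (which ends in aromatisation of ring A to a naphthalenediol) or by hydration before the hindered aryl–rhodium adds, and the electron-rich boronate may protodeboronate. The fallback is a radical cross-coupling that needs neither an o-QM nor aqueous base; it sets out from 10 and 4. Compound 10 is brominated as in step 7 and bromide 11 is isolated. Compound 4 is converted through 5 (n-BuLi, then ZnBr2) into (4-isopropoxy-8-methoxynaphthalen-1-yl)zinc bromide F1. A stereoconvergent Negishi arylation of racemic 11 with F1 (NiBr2(dme), chiral bis(oxazoline) ligand, THF/DMA, −20 °C) should give (S)-8-(4-isopropoxy-8-methoxynaphthalen-1-yl)-4-methoxy-5-oxo-5,6,7,8-tetrahydronaphthalen-1-yl acetate F2. K2CO3 in MeOH removes the acetate and the route is rejoined at 15.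

Step 7. Electrophilic bromination of ring B or bromination next to the ketone may compete with hydrogen abstraction at C4, and the bromide may lose HBr with aromatisation of ring A. The fallback replaces the radical C–H bromination by a two-electron phenol oxidation; it sets out from 9. Ag2O in CH2Cl2 oxidises the o-alkyl-p-methoxyphenol 9 to o-QM 14 (the behaviour of chromanol-type phenols), which morpholine present in the flask traps as 5-hydroxy-8-methoxy-4-(morpholin-4-yl)-3,4-dihydronaphthalen-1(2H)-one F3. This Mannich-type base takes the place of 12 in step 8, where warming with base releases the amine and regenerates 14, and the route is rejoined at 15.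

Step 5. Methanol may attack ortho instead of para to the phenolic oxygen, the oxidation may stop short of the monoketal, or the ketal may hydrolyse to the quinone before zinc reduces it, which would end in over-reduction to the hydroquinone. The fallback installs O8 through the quinone and differentiates the two hydroxyls by chelation; it sets out from 7. K2[ON(SO3)2] in phosphate-buffered acetone/water (Teuber reaction) oxidises 7 to 6,7-dihydronaphthalene-1,4,5(8H)-trione F4. Na2S2O4 reduces this to 5,8-dihydroxy-3,4-dihydronaphthalen-1(2H)-one F5. Ac2O (1 equiv) in pyridine at 0 °C acetylates only the non-chelated 5-OH to give 4-hydroxy-5-oxo-5,6,7,8-tetrahydronaphthalen-1-yl acetate F6. MeI/Ag2O methylates the chelated 8-OH and the route is rejoined at 10.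

**Further compounds**

F1 | step 8 | (4-isopropoxy-8-methoxynaphthalen-1-yl)zinc bromide | COc1cccc2c(OC(C)C)ccc([Zn]Br)c12
F2 | step 8 | (S)-8-(4-isopropoxy-8-methoxynaphthalen-1-yl)-4-methoxy-5-oxo-5,6,7,8-tetrahydronaphthalen-1-yl acetate | COc1cccc2c(OC(C)C)ccc([C@@H]3CCC(=O)c4c(OC)ccc(OC(C)=O)c43)c12
F3 | step 7 | 5-hydroxy-8-methoxy-4-(morpholin-4-yl)-3,4-dihydronaphthalen-1(2H)-one (racemic) | COc1ccc(O)c2c1C(=O)CCC2N1CCOCC1
F4 | step 5 | 6,7-dihydronaphthalene-1,4,5(8H)-trione | O=C1C=CC(=O)C2=C1C(=O)CCC2
F5 | step 5 | 5,8-dihydroxy-3,4-dihydronaphthalen-1(2H)-one | O=C1CCCc2c(O)ccc(O)c12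
F6 | step 5 | 4-hydroxy-5-oxo-5,6,7,8-tetrahydronaphthalen-1-yl acetate | CC(=O)Oc1ccc(O)c2c1CCCC2=O
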